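Remark on the chemistry: atoms carry the numbers of the bicyclic terpenoid skeleton (C3 carbinol, C4 CMe2, C5 and C10 ring fusion, C8 the ring carbon bearing =CH2, C9 the ring carbon bearing the chain, C11 and C12 the chain methylenes, C13=C14 the first chain alkene; β is the face of the C10 methyl). Compound 3 (minor C6 epimer) and compound 22 (C11 epimers) are carried as mixtures, because those centres vanish in the following step.

## Structural features

The target (C30H50O) is a trans-fused decalin. Ring A (C1–C5, C10) carries an equatorial 3β-hydroxyl next to the C4 gem-dimethyl carbon. Ring B (C5–C10) carries an exocyclic methylene on C8 and, on C9, a sixteen-carbon chain: two methylenes (C11, C12) followed by three trisubstituted alkenes, two of them E and the last an isopropylidene end.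

Three stereocentres are contiguous (C5, the quaternary C10 with its angular methyl, and C9), and the fourth, C3, is separated from C5 only by the quaternary C4. The chain on C9 is equatorial and on the same face as the C10 methyl.

The fragile parts are the exocyclic alkene, which is the less stable isomer and lies next to the allylic C9–H, and the skipped triene, which cyclises or isomerises under acid. The late steps therefore have to be neutral or basic and non-isomerising.

The real difficulty is threefold: the quaternary C10 between two stereocentres, the fully substituted C4 next to the carbinol, and the attachment of the chain to the hindered C9 with the right configuration while the alkene stays exocyclic.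

The pattern "CMe2 carbon on C5 of a six-membered ring whose C8 bears one carbon and whose C9 can be a carbonyl" is the isopropenyl-cyclohexenone pattern of carvone. All ten carvone carbons are used: the six of ring B, the C8 exocyclic carbon, C4 and both C4 methyl groups (the CH3 and the CH2 of the isopropenyl group). A count that credits carvone with only one C4 methyl leaves it one carbon short. The C10 methyl (iodomethane), C1–C3 (allyl bromide), C11 (carbon monoxide) and the fifteen carbons from C12 onward (farnesyl bromide) complete the thirty.

The key step exploits the isopropenyl alkene on C5 and an aldehyde at the end of a three-carbon arm on C10. Hydrogen-atom transfer turns the alkene into the tertiary C4 radical, which bonds to C3, closes ring A and creates the gem-dimethyl group and the carbinol at once.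

## Logic of the disconnections

O–Si bond at C3 (24 from 23). No skeletal bond is cut. The carbinol is masked as a silyl ether because the steps between 10 and 23 use hydride, amide base, an enolate sulfonylation and organolithium reagents. The demand on the forward step is removal without acid, so that the C8 methylene and the triene are not disturbed.

C11–C12 (23 from 22, and 22 from 19 and 20). The cut lies between two sp3 methylenes, remote from every stereocentre, and divides the molecule into a fifteen-carbon bicyclic half and a fifteen-carbon acyclic half. All three chain alkenes arrive with their geometry already fixed in 20. The demand is a C11 nucleophile whose activating group can be removed without trace. A sulfone serves, because in 22 its carbon is homoallylic to both neighbouring alkenes, so its reductive removal to 23 cannot shift or scramble a double bond.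

C11–S and the C11 oxidation level (19 from 18, 18 from 17, 17 from 16). These are functional-group changes that trace C11 back to an ester carbon. The gain is that an ester on C9 can be used to control C9 and the alkene position. The demands are a substitution at a β-branched primary carbon and a sulfur oxidation that spares the exocyclic alkene.

C9–H and the alkene position (16 from 14). Moving the double bond from C8=CH2 into conjugation (C8=C9) removes the C9 stereocentre and the fragile exocyclic alkene in one retrosynthetic move. The forward step must remove a hydrogen from the C8 methyl and not from C7, and must deliver the proton to C9 from the α face.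

C9–C11 (14 from 13, 13 from 11). The ester carbon is cut from C9 and traced to a one-carbon carbonylation of an enol sulfonate, which in turn comes from the enone of 11 by 1,4-reduction. This reveals the ring B enone with C9 carbonyl, C7=C8 and C8 methyl. The demand, a regiodefined C8=C9 enolate, is met structurally because C10 carries no hydrogen.

O–Si bond at C3 (11 from 10). Protection only; the demand is silylation of a hindered carbinol without touching the enone.

C3–C4 (10 from 9). This is the strategic cut, between the carbinol carbon and the quaternary C4. It opens ring A, removes the C3 stereocentre and the quaternary C4, and leaves a monocyclic compound with an isopropenyl group on C5 and a 3-oxopropyl arm on C10. The forward step must generate a tertiary C4 radical from the alkene in the presence of the enone, add it to the aldehyde carbon and place the C3 oxygen equatorial.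

C3 oxidation level (9 from 8, 8 from 6). The aldehyde is traced to a terminal alkene, so that the arm becomes an allyl group that an enolate alkylation can introduce. The demand is discrimination of the monosubstituted alkene from the isopropenyl group and from the enone carbonyl.

C10–C1 (6 from 3 and 4). The bond from the quaternary carbon to the three-carbon arm is cut. The quaternary stereocentre is then made by substrate control, and the demand is entry of the electrophile anti to the C5 substituent.

C10–CH3 (3 from 1). The last cut removes the angular methyl and arrives at 1, which supplies ring B, the C8 carbon, C4 with both its methyls and the C5 configuration. The demand is kinetic deprotonation on the saturated side of the carbonyl and mono-alkylation. The order (methyl first, arm second) fixes which group ends up anti to the C5 substituent.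

## Other disconnections considered

Alternative 1: The cut removes C9 together with its whole chain from ring B (bonds C8–C9 and C9–C10). This leaves the ring-contracted trans-hydrindanone A2, whose C8 carbonyl is bonded directly to C10, and the bis(methylseleno)acetal A3 of the sixteen-carbon chain aldehyde. Forward, selenium–lithium exchange on A3 would give the C9 carbanion, which adds to the C8 carbonyl of A2. Electrophilic activation of selenium in the adduct would then drive a 1,2-shift of C10 from C8 to C9 and give the ring-expanded ketone A1 after equilibration of C9.
- In its favour: the full chain and C9 arrive in one operation, and the C8 ketone of A1 is the direct handle for the methylene group. Only Wittig methylenation and desilylation would remain. In convergence and in the number of steps after the key step this plan is better than the chosen one (two or three against ten). The ring-expansion type is also established, which is an advantage over a key step that extends precedent.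
- Against it here: A2 is not a chiral-pool compound. A trans-fused hydrindanone with three stereocentres and the quaternary C4 would need its own enantioselective synthesis, likely longer than the four steps that lead to 9. The shift must select the quaternary C10 over the C7 methylene. The carbanion has to add to a neopentyl ketone that can enolise towards C7. Selenium must be activated by an electrophile in the presence of three nucleophilic trisubstituted alkenes.
- Comparison: on structure, this plan builds ring B last and leaves ring A and C4 to an earlier phase, whereas the chosen plan takes ring B, C5 and all of C4 from one starting material. On mechanism, a cationic rearrangement with a migratory-aptitude question stands against a radical closure with a chemoselectivity question. On total step economy the chosen plan is expected to be equal or better once the route to A2 is counted.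

Alternative 2: The cut is a retro-Diels–Alder opening of ring A at C4–C5 and C1–C10, to the silyloxy diene A5 (C1=C2–C3(OSi)=C4Me2) and the enynal A6. Forward, the chiral oxazaborolidinium triflimide would bind the aldehyde of A6 and direct an endo, face-selective [4+2] cycloaddition to A4. In A4, C5 and the quaternary C10 are set together, and the C3 oxygen, both C4 methyls, the future C9 (formyl carbon) and the future C6–C8 and methylene carbons (butynyl group) are in place.
- In its favour: two skeletal bonds and two adjacent stereocentres are made in one catalytic step from achiral compounds, against one bond and one stereocentre in the chosen key step. Either enantiomer is available by choice of catalyst, whereas the chosen plan depends on the chiral pool. On these points it is the better plan.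
- Against it here: the diene terminus C4 is fully substituted. This disfavours the s-cis conformer and forces a quaternary carbon to bond to the β-carbon of a hindered α-methyl enal, so a stepwise Mukaiyama–Michael pathway or loss of the silyl enol ether under the strong Lewis acid are real competitors. C3 is left as an enol ether and must be set later by ketone reduction. After A4, ring B does not yet exist: the C8–C9 closure, the attachment of the chain to C9 with control of that centre, and the exocyclic alkene are all still open.
- Comparison: on mechanism, a catalyst-controlled concerted cycloaddition is cleaner in principle than a substrate-controlled radical closure. On structure, the chosen plan has ring B and the C8/C9 handles from the start. On step economy, the sequence after A4 is expected to be longer than the ten steps that follow 10.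

Alternative 3: The cut is C9–C10, made through a [3,3] relationship. The acid A7 is traced to the six-membered lactone A8, in which the C11 carboxyl is esterified by an allylic C6 carbinol attached to a ring A cyclohexene (C5=C10). Forward, enolisation and O-silylation of A8 would give the silyl ketene acetal A9. Because C9 and C6 are tied together by C8 and C7, the rearrangement can only pass through a boat. C9 bonds to C10 on the α face, the C6–O bond breaks, and the carbocyclic ring B of A7 replaces the lactone, with the C6 configuration transferred to the quaternary C10.
- In its favour: the quaternary stereocentre is made by a sigmatropic chirality transfer of an established kind, which is better precedented than the chosen key step. C11 arrives bonded to C9 in the key step, where the chosen plan needs steps 7 and 8 to attach it. On these two points it is the better plan. The later C11 chemistry (reduction, sulfone, coupling with 20) would be the same in both.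
- Against it here: the new bond is made to a fully substituted alkene carbon through an enforced boat. The carboxyl of A7 sits on the wrong (α) face of C9 and must be epimerised. C5, which the chosen plan takes from 1, has to be created afterwards by hydrogenation of C5=C6 from the α face. The C8 ketal must be hydrolysed and methylenated. A8, with its C3 and C6 stereocentres, needs a multi-step synthesis of its own.
- Comparison: on mechanism both plans rely on substrate control, pericyclic here and radical there. On structure this plan solves C10 elegantly but postpones C5 and the methylene group. On step economy it is expected to be longer than fifteen steps.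

Key step: step 5

Step 1
Reactants: 1 (R)-(–)-carvone
Product: 3 (5R,6S)-6-methylcarvone, via lithium dienolate 2 (not isolated)
Conditions: LiN(i-Pr)2 (1.05 equiv), THF, –78 °C; MeI, –78 → 0 °C
Reagents that add atoms: iodomethane, CI
Why: Kinetic deprotonation on the saturated side of the enone carbonyl gives the cross-conjugated dienolate, which is C-methylated (enolate alkylation). The configuration of the new centre (mainly methyl anti to the isopropenyl group) does not matter, because the centre is planarised again in step 2.

Step 2
Reactants: 3 (5R,6S)-6-methylcarvone; 4 allyl bromide
Product: 6 (5S,6S)-6-allyl-6-methylcarvone, via lithium enolate 5 (not isolated)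
Conditions: LiN(i-Pr)2 (1.2 equiv), THF/DMPU, –78 °C; allyl bromide, –78 → –20 °C
Reagents that add atoms: none
Why: Enolate alkylation of the fully substituted enolate with a reactive allylic halide. The electrophile enters on the face anti to the neighbouring isopropenyl group, so the allyl group (future C1–C3) ends trans to C4 and the methyl cis, which is the C5/C10 relationship of a trans-decalin.

Step 3
Reactants: 6 (5S,6S)-6-allyl-6-methylcarvone
Product: 8 (5S,6S)-6-(3-hydroxypropyl)-6-methylcarvone, via B-alkyl-9-BBN adduct 7 (not isolated)
Conditions: 9-BBN (1.2 equiv), THF, 0 °C → rt; then NaBO3·4H2O, THF/H2O, rt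
Reagents that add atoms: 9-borabicyclo[3.3.1]nonane, B1C2CCCC1CCC2 (atoms kept only in 7); sodium perborate, [Na+].[O-]OB=O (oxygen of 8)
Why: Anti-Markovnikov hydroboration–oxidation. The bulky dialkylborane should select the monosubstituted allyl alkene over the 1,1-disubstituted isopropenyl group beside the quaternary carbon and over the hindered conjugated carbonyl, and perborate avoids the strongly basic peroxide that would epoxidise the enone.

Step 4
Reactants: 8 (5S,6S)-6-(3-hydroxypropyl)-6-methylcarvone
Product: 9 3-[(1S,6S)-1,3-dimethyl-2-oxo-6-(prop-1-en-2-yl)cyclohex-3-en-1-yl]propanal
Conditions: Dess–Martin periodinane, CH2Cl2, 0 °C → rt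
Reagents that add atoms: none
Why: Dess–Martin oxidation of a primary alcohol to the aldehyde under non-basic conditions. The absence of base avoids intramolecular Michael addition of the aldehyde enolate to the enone, and the aldehyde is used without storage.

Step 5
Reactants: 9 3-[(1S,6S)-1,3-dimethyl-2-oxo-6-(prop-1-en-2-yl)cyclohex-3-en-1-yl]propanal
Product: 10 (4aS,6S,8aS)-6-hydroxy-2,5,5,8a-tetramethyl-4a,5,6,7,8,8a-hexahydronaphthalen-1(4H)-one
Conditions: Fe(acac)3 (30 mol%), PhSiH3 (2.5 equiv, slow addition), degassed EtOH (0.02 M), 50 °C
Reagents that add atoms: none
Why: Proposed new method: the iron hydride formed from Fe(acac)3, PhSiH3 and ethanol should transfer a hydrogen atom to the terminal CH2 of the isopropenyl group, the tertiary C4 radical should add to the aldehyde carbon C3, and the C3 alkoxy radical should be reduced by divalent iron and protonated by ethanol, which returns trivalent iron; the closest known reaction type is the iron-hydride hydrogen-atom-transfer reductive cyclisation of alkenyl ketones to tertiary cycloalkanols, supported by the classical tin-hydride 6-exo closure of alkyl radicals onto aldehydes. Ring A closes in the 6-exo-trig mode at the carbonyl carbon, and the other π bonds are out of reach because closure onto C7, C8 or C9 would need a four-membered or bridged ring. The ring fusion is not at stake: C5 and C10 were fixed in steps 1 and 2 with both arms equatorial on ring B, so the new ring can only be trans-fused. The one new stereocentre, C3, is controlled by the chair-like transition state with the carbonyl oxygen pseudo-equatorial, away from the axial hydrogens on C1 and C5, which gives the 3β (S) carbinol; because the addition is reversible, the more stable equatorial alkoxy radical is also the one expected to be trapped. The selectivity needed is hydrogen-atom transfer to the isopropenyl group and not to the enone, and the substrate secures it because the electron-rich 1,1-disubstituted alkene accepts the hydrogen atom much faster than the trisubstituted, electron-poor and more hindered C7=C8 bond. High dilution and slow silane addition should keep the C4 radical from being reduced before it cyclises.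

Step 6
Reactants: 10 bicyclic 3β-hydroxy enone
Product: 11 3β-tert-butyldimethylsilyl ether of 10
Conditions: TBSOTf, 2,6-lutidine, CH2Cl2, –78 → 0 °C
Reagents that add atoms: tert-butyldimethylsilyl trifluoromethanesulfonate, CC(C)(C)[Si](C)(C)OS(=O)(=O)C(F)(F)F
Why: Silylation of a hindered secondary alcohol beside the gem-dimethyl carbon needs the silyl triflate. The ether should then survive the hydride, amide-base, palladium and organolithium steps that follow.

Step 7
Reactants: 11 3β-silyloxy enone
Product: 13 C8=C9 enol triflate (C9–OTf, C8 methyl), via lithium enolate 12 (not isolated)
Conditions: LiBH(s-Bu)3 (1.1 equiv), THF, –78 °C; then PhNTf2, –78 → 0 °C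
Reagents that add atoms: N-phenylbis(trifluoromethanesulfonimide), O=S(=O)(N(c1ccccc1)S(=O)(=O)C(F)(F)F)C(F)(F)F
Why: Conjugate hydride reduction of a cyclohexenone with a hydrogen on its β-carbon and a carbonyl shielded by the quaternary C10, followed by O-sulfonylation of the enolate. The enolate can only be C8=C9 because C10 carries no hydrogen.

Step 8
Reactants: 13 C8=C9 enol triflate
Product: 14 conjugated methyl ester (C9–CO2Me, C8=C9, C8 methyl)
Conditions: Pd(PPh3)4 (10 mol%), CO (1 atm), MeOH, Et3N, DMF, 65 °C
Reagents that add atoms: carbon monoxide, [C-]#[O+]; methanol, CO
Why: Palladium-catalysed alkoxycarbonylation of an enol triflate (oxidative addition to zerovalent palladium, CO insertion, methanolysis) installs C11 on C9. The silyl ether and the tetrasubstituted alkene are inert.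

Step 9
Reactants: 14 conjugated methyl ester
Product: 16 β,γ-unsaturated methyl ester (C8=CH2, 9α-H, C11 ester β), via lithium dienolate 15 (not isolated)
Conditions: LiN(i-Pr)2 (2 equiv), THF/DMPU, –78 → –30 °C; then sat. aq. NH4Cl, –78 °C
Reagents that add atoms: none
Why: Deconjugative α-protonation of an ester dienolate. The amide base should remove a γ-hydrogen from the C8 methyl, which is cis to the ester across C8=C9, and kinetic protonation at C9 then leaves the alkene exocyclic. The proton enters from the α face, opposite the axial C10 methyl, which sets C9 with the ester equatorial.

Step 10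
Reactants: 16 β,γ-unsaturated methyl ester
Product: 17 C11 primary alcohol (3β-silyloxy, C8=CH2)
Conditions: LiAlH4, Et2O, 0 °C
Reagents that add atoms: none
Why: Hydride reduction of the ester to the primary alcohol. The isolated alkene and the silyl ether are untouched, and the cold, short reaction leaves no time for C9 epimerisation or reconjugation.

Step 11
Reactants: 17 C11 primary alcohol
Product: 18 C11 phenyl sulfide
Conditions: PhSSPh, n-Bu3P, pyridine, rt → 50 °C
Reagents that add atoms: diphenyl disulfide, c1ccc(SSc2ccccc2)cc1
Why: Phosphine–disulfide thioetherification of a primary alcohol (Hata reaction; SN2 at C11 through the alkoxyphosphonium ion). The only free hydroxyl is the primary one.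

Step 12
Reactants: 18 C11 phenyl sulfide
Product: 19 C11 phenyl sulfone
Conditions: (NH4)6Mo7O24·4H2O (10 mol%), 30% H2O2, EtOH, 0 °C → rt
Reagents that add atoms: hydrogen peroxide, OO
Why: Molybdate-catalysed peroxide oxidation takes the sulfide to the sulfone and leaves the unactivated exocyclic alkene alone, whereas a peracid would compete for that alkene.

Step 13
Reactants: 19 C11 phenyl sulfone; 20 (2E,6E)-farnesyl bromide
Product: 22 C11-farnesylated sulfone, via α-lithio sulfone 21 (not isolated)
Conditions: n-BuLi (1.1 equiv), THF/DMPU, –78 °C; 20, –78 → –20 °C
Reagents that add atoms: none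
Why: Alkylation of an α-sulfonyl carbanion with a primary allylic bromide (SN2 at the CH2Br carbon, the sulfone coupling used in Julia-type chain assembly) forms C11–C12 with both E alkenes of the chain untouched. The C11 centre is a mixture that disappears in step 14.

Step 14
Reactants: 22 C11-farnesylated sulfone
Product: 23 3β-silyl ether of the target
Conditions: Na/Hg (6% Na), Na2HPO4, MeOH/THF, –20 → 0 °C
Reagents that add atoms: none
Why: Reductive desulfonylation by electron transfer. The sulfonyl carbon is homoallylic to both the C8 methylene and C13=C14, so neither allylic transposition nor loss of alkene geometry is possible, and isolated alkenes are not reduced.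

Step 15
Reactants: 23 3β-silyl ether of the target
Product: 24 (2S,4aR,5S,8aR)-1,1,4a-trimethyl-6-methylidene-5-[(3E,7E)-4,8,12-trimethyltrideca-3,7,11-trien-1-yl]decahydronaphthalen-2-ol
Conditions: TBAF, THF, 60 °C
Reagents that add atoms: none
Why: Fluoride cleavage of the silyl ether under non-acidic conditions, chosen because acid could isomerise the exocyclic alkene or cyclise the polyene. The hindered C3 ether needs warming.

## Compound list

1 | (R)-(–)-carvone, (5R)-2-methyl-5-(prop-1-en-2-yl)cyclohex-2-en-1-one | CC1=CC[C@@H](C(C)=C)CC1=O | starting material
2 | lithium dienolate of 1 (O–Li on the carbonyl carbon, new double bond to the former CH2 beside it, enone alkene retained) | CC1=CC[C@@H](C(C)=C)C=C1O[Li] | intermediate (not isolated)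
3 | (5R,6S)-2,6-dimethyl-5-(prop-1-en-2-yl)cyclohex-2-en-1-one (trans-6-methylcarvone; minor cis epimer carried along) | CC1=CC[C@@H](C(C)=C)[C@H](C)C1=O | intermediate
4 | allyl bromide (3-bromoprop-1-ene) | C=CCBr | starting material
5 | lithium enolate of 3 (O–Li on the carbonyl carbon, double bond to the methyl-bearing carbon beside it) | CC1=CC[C@@H](C(C)=C)C(C)=C1O[Li] | intermediate (not isolated)
6 | (5S,6S)-6-allyl-2,6-dimethyl-5-(prop-1-en-2-yl)cyclohex-2-en-1-one (allyl trans to isopropenyl) | CC1=CC[C@@H](C(C)=C)[C@](C)(CC=C)C1=O | intermediate
7 | 9-{3-[(1S,6S)-1,3-dimethyl-2-oxo-6-(prop-1-en-2-yl)cyclohex-3-en-1-yl]propyl}-9-borabicyclo[3.3.1]nonane | CC1=CC[C@@H](C(C)=C)[C@](C)(CCCB2C3CCCC2CCC3)C1=O | intermediate (not isolated)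
8 | (5S,6S)-6-(3-hydroxypropyl)-2,6-dimethyl-5-(prop-1-en-2-yl)cyclohex-2-en-1-one | CC1=CC[C@@H](C(C)=C)[C@](C)(CCCO)C1=O | intermediate
9 | 3-[(1S,6S)-1,3-dimethyl-2-oxo-6-(prop-1-en-2-yl)cyclohex-3-en-1-yl]propanal (key-step precursor) | CC1=CC[C@@H](C(C)=C)[C@](C)(CCC=O)C1=O | intermediate
10 | (4aS,6S,8aS)-6-hydroxy-2,5,5,8a-tetramethyl-4a,5,6,7,8,8a-hexahydronaphthalen-1(4H)-one (3β-OH, 5α-H, 10β-CH3, C9 ketone, C7=C8; key-step product) | CC1=CC[C@H]2C(C)(C)[C@@H](O)CC[C@]2(C)C1=O | intermediate
11 | (4aS,6S,8aS)-6-[(tert-butyldimethylsilyl)oxy]-2,5,5,8a-tetramethyl-4a,5,6,7,8,8a-hexahydronaphthalen-1(4H)-one | CC1=CC[C@H]2C(C)(C)[C@@H](O[Si](C)(C)C(C)(C)C)CC[C@]2(C)C1=O | intermediate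
12 | lithium enolate from 1,4-reduction of 11 (C9–OLi, C8=C9, C7 now CH2) | CC1=C(O[Li])[C@@]2(C)CC[C@H](O[Si](C)(C)C(C)(C)C)C(C)(C)[C@@H]2CC1 | intermediate (not isolated)
13 | enol triflate: 6-[(tert-butyldimethylsilyl)oxy]-2,5,5,8a-tetramethyl-3,4,4a,5,6,7,8,8a-octahydronaphthalen-1-yl trifluoromethanesulfonate (3β-OTBS, 5α-H, 10β-CH3) | CC1=C(OS(=O)(=O)C(F)(F)F)[C@@]2(C)CC[C@H](O[Si](C)(C)C(C)(C)C)C(C)(C)[C@@H]2CC1 | intermediate
14 | methyl 6-[(tert-butyldimethylsilyl)oxy]-2,5,5,8a-tetramethyl-3,4,4a,5,6,7,8,8a-octahydronaphthalene-1-carboxylate (conjugated ester, C8=C9; 3β-OTBS, 5α-H, 10β-CH3) | CC1=C(C(=O)OC)[C@@]2(C)CC[C@H](O[Si](C)(C)C(C)(C)C)C(C)(C)[C@@H]2CC1 | intermediate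
15 | lithium dienolate of 14 (C9=C11(OMe)OLi, C8=CH2) | C=C1CC[C@H]2C(C)(C)[C@@H](O[Si](C)(C)C(C)(C)C)CC[C@]2(C)C1=C(OC)O[Li] | intermediate (not isolated)
16 | methyl 6-[(tert-butyldimethylsilyl)oxy]-5,5,8a-trimethyl-2-methylidenedecahydronaphthalene-1-carboxylate (3β-OTBS, 5α-H, 9α-H, 10β-CH3, ester β-equatorial) | C=C1CC[C@H]2C(C)(C)[C@@H](O[Si](C)(C)C(C)(C)C)CC[C@]2(C)[C@H]1C(=O)OC | intermediate
17 | {6-[(tert-butyldimethylsilyl)oxy]-5,5,8a-trimethyl-2-methylidenedecahydronaphthalen-1-yl}methanol (same configuration as 16) | C=C1CC[C@H]2C(C)(C)[C@@H](O[Si](C)(C)C(C)(C)C)CC[C@]2(C)[C@H]1CO | intermediate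
18 | C11 phenyl sulfide of 17 (CH2OH replaced by CH2SPh) | C=C1CC[C@H]2C(C)(C)[C@@H](O[Si](C)(C)C(C)(C)C)CC[C@]2(C)[C@H]1CSc1ccccc1 | intermediate
19 | C11 phenyl sulfone (CH2SO2Ph on C9; 3β-OTBS, C8=CH2) | C=C1CC[C@H]2C(C)(C)[C@@H](O[Si](C)(C)C(C)(C)C)CC[C@]2(C)[C@H]1CS(=O)(=O)c1ccccc1 | intermediate
20 | (2E,6E)-farnesyl bromide, (2E,6E)-1-bromo-3,7,11-trimethyldodeca-2,6,10-triene | CC(C)=CCC/C(C)=C/CC/C(C)=C/CBr | starting material
21 | C11-lithio derivative of sulfone 19 | C=C1CC[C@H]2C(C)(C)[C@@H](O[Si](C)(C)C(C)(C)C)CC[C@]2(C)[C@H]1C([Li])S(=O)(=O)c1ccccc1 | intermediate (not isolated)
22 | 11-(phenylsulfonyl) derivative of 23 (farnesyl on C11; mixture of C11 epimers) | C=C1CC[C@H]2C(C)(C)[C@@H](O[Si](C)(C)C(C)(C)C)CC[C@]2(C)[C@H]1C(C/C=C(\C)CC/C=C(\C)CCC=C(C)C)S(=O)(=O)c1ccccc1 | intermediate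
23 | tert-butyldimethylsilyl ether of the target (3S,5R,9S,10R) | C=C1CC[C@H]2C(C)(C)[C@@H](O[Si](C)(C)C(C)(C)C)CC[C@]2(C)[C@H]1CC/C=C(\C)CC/C=C(\C)CCC=C(C)C | intermediate
24 | (2S,4aR,5S,8aR)-1,1,4a-trimethyl-6-methylidene-5-[(3E,7E)-4,8,12-trimethyltrideca-3,7,11-trien-1-yl]decahydronaphthalen-2-ol (CNP0192094.1) | C=C1CC[C@H]2C(C)(C)[C@@H](O)CC[C@]2(C)[C@H]1CC/C=C(\C)CC/C=C(\C)CCC=C(C)C | target

## Step count and least certain steps

Total: 15 steps. Longest linear sequence: 15 steps, from 1 to 24; 4 and 20 are commercial and enter in steps 2 and 13.

Step 5 (key step, the one step that carries the new-method label).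
- What may go wrong: the C4 radical may be reduced before it cyclises, or the closure may reverse by β-scission of the C3 alkoxy radical back to the stabilised tertiary radical, so that the isopropenyl group is merely hydrogenated. Less likely are hydrogen-atom transfer to the enone followed by closure of C8 onto the aldehyde, and incomplete equatorial control at C3.
- Fallback (known chemistry): it sets out from 8 and comes back at 10. One-pot oxidative conversion of the primary alcohol with TEMPO (cat.), PhI(OAc)2 and NH4OAc in MeCN/H2O would give 3-[(1S,6S)-1,3-dimethyl-2-oxo-6-(prop-1-en-2-yl)cyclohex-3-en-1-yl]propanenitrile F1. The established iron-hydride hydrogen-atom-transfer cyclisation of alkenyl nitriles (Fe(acac)3, PhSiH3, EtOH, 60 °C, hydrolytic work-up) would then form the same C3–C4 bond through an iminyl radical and deliver the bicyclic 3,9-dione F2. Reduction of the saturated C3 ketone in the presence of the hindered conjugated C9 ketone (NaBH4, MeOH/CH2Cl2, –78 °C), with axial hydride delivery, gives the equatorial carbinol of 10.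
- Correction at C3: should step 5 close the ring but form some of the 3α-epimer of 10 F3, the epimer mixture would be oxidised with Dess–Martin periodinane to F2 and reduced in the same way.

Step 9.
- What may go wrong: loss of regiocontrol in the deprotonation (a C7 hydrogen instead of a C8-methyl hydrogen, which moves the alkene into the ring), protonation at the γ-carbon, which returns 14, or protonation of C9 from the β face.
- Fallback: it sets out from 14 and comes back at 16. Photochemical deconjugation (254 nm, hexane, catalytic 1,2-dimethylimidazole) replaces the base. The excited ester can abstract a γ-hydrogen only from the carbon cis to it, the C8 methyl, through a six-membered array. This gives the photodienol F4, whose ketonisation at C9 from the open α face leads to 16.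

Step 3.
- What may go wrong: partial 1,2-reduction of the C9 carbonyl by the borane, or epoxidation of the enone during the oxidative work-up.
- Fallback: it sets out from 6 and comes back at 9, bypassing 8. The enone is removed first by LiAlH4 reduction (Et2O, –78 °C) to the allylic alcohol F5 (the epimer with OH cis to the quaternary methyl is drawn; either epimer serves). Hydroboration with 9-BBN and a standard NaOH/H2O2 work-up gives the diol F6. One double oxidation with Dess–Martin periodinane restores the enone and forms the aldehyde.

Step 7.
- What may go wrong: competing 1,2-reduction of the hindered carbonyl, or sluggish O-sulfonylation of the boron-associated, fully substituted enolate.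

## Further compounds

F1 | step 5 | 3-[(1S,6S)-1,3-dimethyl-2-oxo-6-(prop-1-en-2-yl)cyclohex-3-en-1-yl]propanenitrile | CC1=CC[C@@H](C(C)=C)[C@](C)(CCC#N)C1=O
F2 | step 5 | (4aS,8aS)-2,5,5,8a-tetramethyl-4a,5,8,8a-tetrahydronaphthalene-1,6(4H,7H)-dione (3-oxo analogue of 10) | CC1=CC[C@H]2C(C)(C)C(=O)CC[C@]2(C)C1=O
F3 | step 5 | 3α-epimer of 10 (axial C3 hydroxyl) | CC1=CC[C@H]2C(C)(C)[C@H](O)CC[C@]2(C)C1=O
F4 | step 9 | photodienol of 14 (C9=C11(OH)OMe, C8=CH2) | C=C1CC[C@H]2C(C)(C)[C@@H](O[Si](C)(C)C(C)(C)C)CC[C@]2(C)C1=C(O)OC
F5 | step 3 | allylic alcohol from 1,2-reduction of 6 (carbinol OH cis to the quaternary methyl) | CC1=CC[C@@H](C(C)=C)[C@](C)(CC=C)[C@H]1O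
F6 | step 3 | diol from hydroboration–oxidation of F5 (3-hydroxypropyl arm, allylic ring carbinol) | CC1=CC[C@@H](C(C)=C)[C@](C)(CCCO)[C@H]1O
A1 | alternative 1 | 8-oxo decalin carrying the full chain on C9 (3β-OTBS, chain equatorial) | O=C1CC[C@H]2C(C)(C)[C@@H](O[Si](C)(C)C(C)(C)C)CC[C@]2(C)[C@H]1CC/C=C(\C)CC/C=C(\C)CCC=C(C)C
A2 | alternative 1 | trans-hydrindanone lacking C9 (C8 carbonyl bonded to C10; 3β-OTBS, 5α-H, 10β-CH3) | O=C1CC[C@H]2C(C)(C)[C@@H](O[Si](C)(C)C(C)(C)C)CC[C@]12C
A3 | alternative 1 | bis(methylseleno)acetal of (4E,8E)-5,9,13-trimethyltetradeca-4,8,12-trienal | C[Se]C([Se]C)CC/C=C(\C)CC/C=C(\C)CCC=C(C)C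
A4 | alternative 2 | Diels–Alder adduct: cyclohexene silyl enol ether with C5 butynyl and C10 methyl and formyl groups | C#CCC[C@H]1C(C)(C)C(O[Si](C)(C)C(C)(C)C)=CC[C@]1(C)C=O
A5 | alternative 2 | tert-butyldimethyl[(4-methylpenta-1,3-dien-3-yl)oxy]silane | C=CC(O[Si](C)(C)C(C)(C)C)=C(C)C
A6 | alternative 2 | (E)-2-methylhept-2-en-6-ynal | C#CCC/C=C(\C)C=O
A7 | alternative 3 | bicyclic C11 acid with C5=C6 alkene and C8 dioxolane (C9 α-carboxyl) | OC(=O)[C@@H]1C2(OCCO2)CC=C3C(C)(C)[C@@H](O[Si](C)(C)C(C)(C)C)CC[C@]13C
A8 | alternative 3 | six-membered lactone: C11 carboxyl esterified by the allylic C6 carbinol on the ring A cyclohexene (C5=C10), C8 dioxolane | O=C1CC2(OCCO2)C[C@H](O1)C1=C(C)CC[C@H](O[Si](C)(C)C(C)(C)C)C1(C)C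
A9 | alternative 3 | trimethylsilyl ketene acetal of A8 | C[Si](C)(C)OC1=CC2(OCCO2)C[C@H](O1)C1=C(C)CC[C@H](O[Si](C)(C)C(C)(C)C)C1(C)C
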